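## Retrosynthetic overview

1. Target 23 ⇐ one-pot hydrogenolysis (three benzyl ethers and one benzylic C–OH) of carbinol 21 ⇐ lactol 17 + aryl Grignard reagent 20. The route avoids the usual Friedel–Crafts union of a flavan with a diarylpropyl cation.
2. 17 ⇐ dihydrocoumarin 16 ⇐ key step: Rh/(R)-SEGPHOS asymmetric 1,4-addition of boronic acid 15 to the flavan-fused coumarin 14. This sets the diarylmethine centre (R), with the flavan 7-OH tied up as the lactone oxygen.
3. 14 ⇐ (2S)-flavan-7-ol 10 by ortho-formylation at C6, then Wittig olefination and lactonisation.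
4. 10 ⇐ flavanone 8 ⇐ Rh/chiral diene asymmetric 1,4-addition of boronic acid 7 to chromone 2, which sets C2 (S), followed by C4 deoxygenation.
5. Ring order: the benzopyranone of 1 is bought; ring C receives its stereocentre in steps 4–5; the lactone ring is annulated (steps 6–7), arylated (step 8) and opened again (steps 9–11).

Assumption: compounds 1, 3, 15 and 18 are bought, and each chiral ligand antipode is assigned from the known facial sense of the parent phenyl additions (to be confirmed on the first batch by chiral HPLC and ECD; the mirror-image ligand is used if the sense is reversed).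

## Route

Step 1
Reactants: 1 7-hydroxychromone
Product: 2 7-[(4-methoxybenzyl)oxy]-4H-chromen-4-one
Conditions: PMBCl (1.2 equiv), K2CO3, DMF, 60 °C
Reagents that add atoms: 4-methoxybenzyl chloride COc1ccc(CCl)cc1
Why: Williamson etherification of the acidic 7-OH, which would otherwise deactivate the chromone as a phenoxide in step 4; the PMB group is later removed by acid in the same pot as the C4 deoxygenation.

Step 2
Reactants: 3 3-bromo-4-methoxyphenol
Product: 4 4-(benzyloxy)-2-bromo-1-methoxybenzene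
Conditions: BnBr, K2CO3, acetone, reflux
Reagents that add atoms: benzyl bromide BrCc1ccccc1
Why: Williamson etherification; the benzyl ether survives every later step until the final hydrogenolysis.

Step 3
Reactants: 4 4-(benzyloxy)-2-bromo-1-methoxybenzene
Product: 7 [5-(benzyloxy)-2-methoxyphenyl]boronic acid, via aryllithium 5 (not isolated), via lithium arylborate 6 (not isolated)
Conditions: n-BuLi, THF, −78 °C; B(Oi-Pr)3, −78 °C → rt; 1 M HCl
Reagents that add atoms: triisopropyl borate CC(C)OB(OC(C)C)OC(C)C; water O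
Why: Bromine–lithium exchange is faster at −78 °C than ortho- or benzylic lithiation, and borate trapping followed by hydrolysis gives the boronic acid (lithiation–borylation).

Step 4
Reactants: 2 7-[(4-methoxybenzyl)oxy]-4H-chromen-4-one; 7 [5-(benzyloxy)-2-methoxyphenyl]boronic acid
Product: 8 (2S)-2-[5-(benzyloxy)-2-methoxyphenyl]-7-[(4-methoxybenzyl)oxy]chroman-4-one
Conditions: [RhCl(C2H4)2]2 (2.5 mol %), (1S,4S)-2,5-diphenylbicyclo[2.2.2]octa-2,5-diene (5.5 mol %), 7 (2.5 equiv), K3PO4 (0.5 equiv), toluene/H2O 10:1, 40 °C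
Reagents that add atoms: none
Why: Hayashi–Miyaura asymmetric 1,4-addition to a chromone, in which the aryl–rhodium bound to the C2-symmetric diene inserts the C2=C3 bond on one enantioface and protonation of the rhodium enolate gives the flavanone; the (S,S)-diene is expected to give 2S by the facial sense known for cyclic enones.

Step 5
Reactants: 8 (2S)-2-[5-(benzyloxy)-2-methoxyphenyl]-7-[(4-methoxybenzyl)oxy]chroman-4-one
Product: 10 (2S)-2-[5-(benzyloxy)-2-methoxyphenyl]chroman-7-ol, via cis-flavan-4-ol 9 (not isolated)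
Conditions: NaBH4, MeOH/THF, 0 °C; extractive work-up; Et3SiH (8 equiv), TFA (10 equiv, added last), CH2Cl2, −20 → 0 °C
Reagents that add atoms: none
Why: Carbonyl reduction followed by ionic hydrogenation, in which the C4 cation (stabilised by the para 7-oxygen and the ring oxygen) is trapped by silane hydride while TFA also cleaves the PMB ether; C2 is not touched because its cation has no para donor and the temperature is low.

Step 6
Reactants: 10 (2S)-2-[5-(benzyloxy)-2-methoxyphenyl]chroman-7-ol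
Product: 12 (2S)-2-[5-(benzyloxy)-2-methoxyphenyl]-7-hydroxychroman-6-carbaldehyde, via hydroxymethyl phenol 11 (not isolated)
Conditions: MgCl2, Et3N, (CH2O)n, MeCN, reflux; 1 M HCl work-up
Reagents that add atoms: paraformaldehyde (as formaldehyde) C=O
Why: Casnati–Skattebøl magnesium-mediated ortho-formylation, where the chelated magnesium phenoxide directs formaldehyde to the ortho position; C6 (para to the ring oxygen, unhindered) reacts in preference to C8 (flanked by two oxygens), as is general for chroman-7-ols.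

Step 7
Reactants: 12 (2S)-2-[5-(benzyloxy)-2-methoxyphenyl]-7-hydroxychroman-6-carbaldehyde
Product: 14 (8S)-8-[5-(benzyloxy)-2-methoxyphenyl]-6,7-dihydro-2H,8H-pyrano[3,2-g]chromen-2-one, via cinnamate ester 13 (not isolated)
Conditions: Ph3P=CHCO2Et (1.3 equiv), PhNEt2, 210 °C
Reagents that add atoms: ethyl (triphenylphosphoranylidene)acetate CCOC(=O)C=P(c1ccccc1)(c1ccccc1)c1ccccc1
Why: Wittig olefination with a stabilised ylide, followed at this temperature by E-to-Z isomerisation and lactonisation onto the neighbouring phenol, gives the linear coumarin.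

Step 8
Reactants: 14 (8S)-8-[5-(benzyloxy)-2-methoxyphenyl]-6,7-dihydro-2H,8H-pyrano[3,2-g]chromen-2-one; 15 [4-(benzyloxy)phenyl]boronic acid
Product: 16 (4R,8S)-8-[5-(benzyloxy)-2-methoxyphenyl]-4-[4-(benzyloxy)phenyl]-3,4,6,7-tetrahydro-2H,8H-pyrano[3,2-g]chromen-2-one
Conditions: Rh(acac)(C2H4)2 (3 mol %), (R)-SEGPHOS (3.3 mol %), 15 (5 equiv, portionwise), 1,4-dioxane/H2O 10:1, 60 °C
Reagents that add atoms: none
Why: Key step, a Hayashi–Miyaura asymmetric 1,4-addition to a coumarin, in which the (R)-SEGPHOS aryl–rhodium adds to C4 on the face that gives (R)-4-arylchroman-2-ones; the lactone tether fixes the alkene geometry and the remote C8 centre leaves the outcome under catalyst control.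

Step 9
Reactants: 16 (4R,8S)-8-[5-(benzyloxy)-2-methoxyphenyl]-4-[4-(benzyloxy)phenyl]-3,4,6,7-tetrahydro-2H,8H-pyrano[3,2-g]chromen-2-one
Product: 17 (4R,8S)-8-[5-(benzyloxy)-2-methoxyphenyl]-4-[4-(benzyloxy)phenyl]-3,4,6,7-tetrahydro-2H,8H-pyrano[3,2-g]chromen-2-ol (lactol, both anomers)
Conditions: i-Bu2AlH (1.2 equiv), CH2Cl2, −78 °C; aq. potassium sodium tartrate
Reagents that add atoms: none
Why: Partial reduction of a lactone, where the tetrahedral aluminate is stable at −78 °C and gives the lactol on work-up; C4 is beta to the carbonyl and cannot epimerise.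

Step 10
Reactants: 18 4-bromo-3-methoxyphenol
Product: 19 4-(benzyloxy)-1-bromo-2-methoxybenzene
Conditions: BnBr, K2CO3, acetone, reflux
Reagents that add atoms: benzyl bromide BrCc1ccccc1
Why: Williamson etherification, which leaves the bromide as the only site for magnesium insertion.

Step 11
Reactants: 17 lactol (4R,8S); 19 4-(benzyloxy)-1-bromo-2-methoxybenzene
Product: 21 (3R)-1-[4-(benzyloxy)-2-methoxyphenyl]-3-[4-(benzyloxy)phenyl]-3-{(2S)-2-[5-(benzyloxy)-2-methoxyphenyl]-7-hydroxychroman-6-yl}propan-1-ol (both C1 epimers), via aryl Grignard reagent 20 (not isolated)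
Conditions: 19 (3.3 equiv), Mg turnings (I2 crystal), THF, 45 °C; then 17, 0 °C → rt; aqueous work-up
Reagents that add atoms: none
Why: Grignard addition to a lactol, in which the first equivalent deprotonates it and releases the open phenoxide–aldehyde and the second adds to the aldehyde; the new carbinol centre is uncontrolled and is removed in step 12.

Step 12
Reactants: 21 carbinol (3R, 2S)
Product: 23 (2S)-6-[(1R)-1-(4-hydroxyphenyl)-3-(4-hydroxy-2-methoxyphenyl)propyl]-2-(5-hydroxy-2-methoxyphenyl)chroman-7-ol, via tetraphenol carbinol 22 (not isolated)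
Conditions: H2 (3 bar), 10% Pd/C, EtOAc/MeOH 1:1, AcOH (10 vol %), rt
Reagents that add atoms: none
Why: Catalytic hydrogenolysis cleaves the three benzyl ethers and then the benzylic C–OH, which is activated by its para-hydroxy and ortho-methoxy groups; the flavan C2–O bond has no para donor and both stereocentres are C–H centres that are not affected.

## Compound list

1 | 7-hydroxy-4H-chromen-4-one (7-hydroxychromone) | O=c1ccoc2cc(O)ccc12 | starting material
2 | 7-[(4-methoxybenzyl)oxy]-4H-chromen-4-one | COc1ccc(COc2ccc3c(c2)occc3=O)cc1 | intermediate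
3 | 3-bromo-4-methoxyphenol | COc1ccc(O)cc1Br | starting material
4 | 4-(benzyloxy)-2-bromo-1-methoxybenzene | COc1ccc(OCc2ccccc2)cc1Br | intermediate
5 | [5-(benzyloxy)-2-methoxyphenyl]lithium (formed in the flask) | COc1ccc(OCc2ccccc2)cc1[Li] | intermediate
6 | lithium [5-(benzyloxy)-2-methoxyphenyl]tri(propan-2-yloxy)borate (formed in the flask) | [Li+].COc1ccc(OCc2ccccc2)cc1[B-](OC(C)C)(OC(C)C)OC(C)C | intermediate
7 | [5-(benzyloxy)-2-methoxyphenyl]boronic acid | COc1ccc(OCc2ccccc2)cc1B(O)O | intermediate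
8 | (2S)-2-[5-(benzyloxy)-2-methoxyphenyl]-7-[(4-methoxybenzyl)oxy]chroman-4-one | COc1ccc(COc2ccc3c(c2)O[C@H](c2cc(OCc4ccccc4)ccc2OC)CC3=O)cc1 | intermediate
9 | (2S,4S)-2-[5-(benzyloxy)-2-methoxyphenyl]-7-[(4-methoxybenzyl)oxy]chroman-4-ol (major 2,4-cis epimer; the C4 epimer converges; crude) | COc1ccc(COc2ccc3c(c2)O[C@H](c2cc(OCc4ccccc4)ccc2OC)C[C@@H]3O)cc1 | intermediate
10 | (2S)-2-[5-(benzyloxy)-2-methoxyphenyl]chroman-7-ol | Oc1ccc2c(c1)O[C@H](c1cc(OCc3ccccc3)ccc1OC)CC2 | intermediate
11 | (2S)-2-[5-(benzyloxy)-2-methoxyphenyl]-6-(hydroxymethyl)chroman-7-ol (formed in the flask) | OCc1cc2c(cc1O)O[C@H](c1cc(OCc3ccccc3)ccc1OC)CC2 | intermediate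
12 | (2S)-2-[5-(benzyloxy)-2-methoxyphenyl]-7-hydroxychroman-6-carbaldehyde | O=Cc1cc2c(cc1O)O[C@H](c1cc(OCc3ccccc3)ccc1OC)CC2 | intermediate
13 | ethyl (2E)-3-{(2S)-2-[5-(benzyloxy)-2-methoxyphenyl]-7-hydroxychroman-6-yl}prop-2-enoate (formed in the flask) | CCOC(=O)/C=C/c1cc2c(cc1O)O[C@H](c1cc(OCc3ccccc3)ccc1OC)CC2 | intermediate
14 | (8S)-8-[5-(benzyloxy)-2-methoxyphenyl]-6,7-dihydro-2H,8H-pyrano[3,2-g]chromen-2-one (flavan-fused coumarin) | O=C1C=Cc2cc3c(cc2O1)O[C@H](c1cc(OCc2ccccc2)ccc1OC)CC3 | intermediate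
15 | [4-(benzyloxy)phenyl]boronic acid | OB(O)c1ccc(OCc2ccccc2)cc1 | starting material
16 | (4R,8S)-8-[5-(benzyloxy)-2-methoxyphenyl]-4-[4-(benzyloxy)phenyl]-3,4,6,7-tetrahydro-2H,8H-pyrano[3,2-g]chromen-2-one | O=C1C[C@H](c2ccc(OCc3ccccc3)cc2)c2cc3c(cc2O1)O[C@H](c1cc(OCc2ccccc2)ccc1OC)CC3 | intermediate
17 | (4R,8S)-8-[5-(benzyloxy)-2-methoxyphenyl]-4-[4-(benzyloxy)phenyl]-3,4,6,7-tetrahydro-2H,8H-pyrano[3,2-g]chromen-2-ol (lactol, both anomers) | OC1C[C@H](c2ccc(OCc3ccccc3)cc2)c2cc3c(cc2O1)O[C@H](c1cc(OCc2ccccc2)ccc1OC)CC3 | intermediate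
18 | 4-bromo-3-methoxyphenol | COc1cc(O)ccc1Br | starting material
19 | 4-(benzyloxy)-1-bromo-2-methoxybenzene | COc1cc(OCc2ccccc2)ccc1Br | intermediate
20 | [4-(benzyloxy)-2-methoxyphenyl]magnesium bromide (formed in the flask) | COc1cc(OCc2ccccc2)ccc1[Mg]Br | intermediate
21 | (3R)-1-[4-(benzyloxy)-2-methoxyphenyl]-3-[4-(benzyloxy)phenyl]-3-{(2S)-2-[5-(benzyloxy)-2-methoxyphenyl]-7-hydroxychroman-6-yl}propan-1-ol (both C1 epimers) | COc1cc(OCc2ccccc2)ccc1C(O)C[C@H](c1ccc(OCc2ccccc2)cc1)c1cc2c(cc1O)O[C@H](c1cc(OCc3ccccc3)ccc1OC)CC2 | intermediate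
22 | (3R)-3-(4-hydroxyphenyl)-1-(4-hydroxy-2-methoxyphenyl)-3-[(2S)-7-hydroxy-2-(5-hydroxy-2-methoxyphenyl)chroman-6-yl]propan-1-ol (both C1 epimers; formed in the flask) | COc1cc(O)ccc1C(O)C[C@H](c1ccc(O)cc1)c1cc2c(cc1O)O[C@H](c1cc(O)ccc1OC)CC2 | intermediate
23 | (2S)-6-[(1R)-1-(4-hydroxyphenyl)-3-(4-hydroxy-2-methoxyphenyl)propyl]-2-(5-hydroxy-2-methoxyphenyl)chroman-7-ol | COc1cc(O)ccc1CC[C@H](c1ccc(O)cc1)c1cc2c(cc1O)O[C@H](c1cc(O)ccc1OC)CC2 | target

## Step count and risks

Total steps: 12. Longest linear sequence: 10 (3 → 4 → 7 → 8 → 10 → 12 → 14 → 16 → 17 → 21 → 23).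

The three steps most likely to fail:

First, step 4. The ortho-methoxy boronic acid and the electron-rich chromone may give slow insertion, protodeboronation, or loss of ee through base-promoted ring opening of the flavanone. The fallback sets out from bromide 4 and comes back at flavanol 10, with the stereocentre set by ketone reduction and Mitsunobu closure instead of arylation. Bromide 4 is lithiated (n-BuLi, THF, −78 °C) and acylated with N-methoxy-N-methylacetamide to give 1-[5-(benzyloxy)-2-methoxyphenyl]ethan-1-one F1. Claisen–Schmidt condensation with purchased 2-hydroxy-4-[(4-methoxybenzyl)oxy]benzaldehyde (KOH, EtOH, rt) gives (2E)-1-[5-(benzyloxy)-2-methoxyphenyl]-3-{2-hydroxy-4-[(4-methoxybenzyl)oxy]phenyl}prop-2-en-1-one F2. Hydrogenation of the C=C bond over Pd/C poisoned with Ph2S (benzyl and PMB ethers and the ketone are kept) gives 1-[5-(benzyloxy)-2-methoxyphenyl]-3-{2-hydroxy-4-[(4-methoxybenzyl)oxy]phenyl}propan-1-one F3. Asymmetric transfer hydrogenation with RuCl[(R,R)-TsDPEN](p-cymene) in HCO2H/Et3N gives (1R)-1-[5-(benzyloxy)-2-methoxyphenyl]-3-{2-hydroxy-4-[(4-methoxybenzyl)oxy]phenyl}propan-1-ol F4. Mitsunobu etherification (PPh3, DIAD, THF, 0 °C) closes ring C with inversion to (2S)-2-[5-(benzyloxy)-2-methoxyphenyl]-7-[(4-methoxybenzyl)oxy]chromane F5, and TFA/Et3SiH in CH2Cl2 at 0 °C removes the PMB group to give 10.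

Second, step 8. The coumarin carries a para oxygen donor, so the aryl–rhodium insertion may stall against protodeboronation, or the ee may be insufficient. The fallback sets out from coumarin 14 (with boronic acid 15) and comes back at lactone 16, separating C–C bond formation from stereocontrol. An oxidative Heck coupling (Pd(OAc)2, 1,10-phenanthroline, O2, DMF, 80 °C; arylpalladation of C3=C4 then beta-hydride elimination) gives (8S)-8-[5-(benzyloxy)-2-methoxyphenyl]-4-[4-(benzyloxy)phenyl]-6,7-dihydro-2H,8H-pyrano[3,2-g]chromen-2-one F6. The C4 centre is then set by copper hydride asymmetric 1,4-reduction (Cu(OAc)2·H2O, the DTBM-SEGPHOS antipode that gives 4R, (EtO)2MeSiH, t-BuOH, toluene, 0 °C → rt), which returns 16. Any over-reduced material is lactol 17, the next compound of the route.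

Third, step 12. The acid-assisted hydrogenolysis may stop at carbinol 22 or at the cyclic ether formed by capture of the benzylic cation by the 7-OH, or it may begin to open ring C of the flavan. The fallback sets out from carbinol 21 and comes back at target 23, removing the benzylic oxygen before any hydrogenation. Treatment of 21 with Et3SiH and BF3·OEt2 in CH2Cl2 at −78 °C (ionic hydrogenation of the cation stabilised by para-benzyloxy and ortho-methoxy groups; any chroman formed by phenol capture re-ionises under the same conditions) gives (2S)-2-[5-(benzyloxy)-2-methoxyphenyl]-6-{(1R)-3-[4-(benzyloxy)-2-methoxyphenyl]-1-[4-(benzyloxy)phenyl]propyl}chroman-7-ol F7. The three benzyl ethers are then cleaved under neutral conditions (H2 1 bar, Pd/C, EtOAc/EtOH, rt, no acid) to give 23.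

## Further compounds

F1 | step 4 | 1-[5-(benzyloxy)-2-methoxyphenyl]ethan-1-one | COc1ccc(OCc2ccccc2)cc1C(C)=O
F2 | step 4 | (2E)-1-[5-(benzyloxy)-2-methoxyphenyl]-3-{2-hydroxy-4-[(4-methoxybenzyl)oxy]phenyl}prop-2-en-1-one | COc1ccc(COc2ccc(/C=C/C(=O)c3cc(OCc4ccccc4)ccc3OC)c(O)c2)cc1
F3 | step 4 | 1-[5-(benzyloxy)-2-methoxyphenyl]-3-{2-hydroxy-4-[(4-methoxybenzyl)oxy]phenyl}propan-1-one | COc1ccc(COc2ccc(CCC(=O)c3cc(OCc4ccccc4)ccc3OC)c(O)c2)cc1
F4 | step 4 | (1R)-1-[5-(benzyloxy)-2-methoxyphenyl]-3-{2-hydroxy-4-[(4-methoxybenzyl)oxy]phenyl}propan-1-ol | COc1ccc(COc2ccc(CC[C@@H](O)c3cc(OCc4ccccc4)ccc3OC)c(O)c2)cc1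
F5 | step 4 | (2S)-2-[5-(benzyloxy)-2-methoxyphenyl]-7-[(4-methoxybenzyl)oxy]chromane | COc1ccc(COc2ccc3c(c2)O[C@H](c2cc(OCc4ccccc4)ccc2OC)CC3)cc1
F6 | step 8 | (8S)-8-[5-(benzyloxy)-2-methoxyphenyl]-4-[4-(benzyloxy)phenyl]-6,7-dihydro-2H,8H-pyrano[3,2-g]chromen-2-one | O=C1C=C(c2ccc(OCc3ccccc3)cc2)c2cc3c(cc2O1)O[C@H](c1cc(OCc2ccccc2)ccc1OC)CC3
F7 | step 12 | (2S)-2-[5-(benzyloxy)-2-methoxyphenyl]-6-{(1R)-3-[4-(benzyloxy)-2-methoxyphenyl]-1-[4-(benzyloxy)phenyl]propyl}chroman-7-ol | COc1cc(OCc2ccccc2)ccc1CC[C@H](c1ccc(OCc2ccccc2)cc1)c1cc2c(cc1O)O[C@H](c1cc(OCc3ccccc3)ccc1OC)CC2
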